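**Plan**

1. Retrosynthetic cuts: (a) the O–CH3 bond of a methyl tetronate, which is the protecting group removed last; (b) the diene σ-bond between the CH=CH carbon and the C(CH3)= carbon, together with the C–CH3 bond on that same carbon; (c) the exocyclic C5=CH bond of the butenolide (ring C); (d) in the right half, the C4–CH2 bond of ring A (the 2,4-disubstituted furan) and the CH2 bridge between ring A and ring B (the 3-furyl ring).
2. Enabling feature: the diene carbon C(CH3)= is an sp2 carbon with two different carbon substituents (CH3 and the vinyl CH), and its partner =CH carries the CH2CH2–ring A chain. It therefore maps onto the CBr2 carbon of a 1,1-dibromoalkene whose two bromides differ only in being cis or trans to that chain, and the neighbouring (E)-CH=CH maps onto a terminal alkyne.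
3. Forward, left half: auxiliary-controlled alkylation, reduction and oxidation to an α-methyl aldehyde, vinylogous aldol with methyl 3-methyltetronate, Z-selective dehydration, alkyne unmasking. Forward, right half: 3-lithiofuran plus 4-bromofuran-2-carbaldehyde, deoxygenation, oxetane opening, oxidation, dibromoolefination.
4. Union: a one-pot hydrozirconation, trans-selective alkenylation and stereoretentive methylation joins the alkyne, the dibromoalkene and Me2Zn into the (E,E)-diene; thiolate demethylation finishes. The helpers (auxiliary, silyl cap, O-methyl group, both bromines) are all removed along the way.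
5. Stereochemistry: the (S) centre comes from the (R)-benzyloxazolidinone auxiliary; 5Z from thermodynamically controlled E1cB dehydration; 4E from syn-hydrozirconation; 6E from the order in which the two bromides are replaced.

Key step: step 13

Remark: 3-methyltetronic acid is taken as a catalogue compound (otherwise it is available in one operation from ethyl 2-methylacetoacetate by bromination and thermal lactonisation); the tetronic acid is carried as its O-methyl ether until the last step.

**Route**

Step 1
Reactants: 1 (4R)-4-benzyl-3-propanoyl-1,3-oxazolidin-2-one; 2 3-bromo-1-(trimethylsilyl)prop-1-yne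
Product: 4 (4R)-4-benzyl-3-[(2S)-2-methyl-5-(trimethylsilyl)pent-4-ynoyl]-1,3-oxazolidin-2-one, via sodium Z-enolate 3 (not isolated)
Conditions: NaN(SiMe3)2, THF, −78 °C; then 2, −78 → −40 °C
Reagents that add atoms: NaN(SiMe3)2, C[Si](C)(C)[N-][Si](C)(C)C.[Na+] (sodium kept only in 3)
Why: Evans asymmetric alkylation, in which the chelated sodium Z-enolate 3 is attacked by the propargylic bromide on the face opposite the C4 benzyl group of the (R)-auxiliary, setting the (2S) centre that becomes the only stereocentre of the target.

Step 2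
Reactants: 4 (4R)-4-benzyl-3-[(2S)-2-methyl-5-(trimethylsilyl)pent-4-ynoyl]-1,3-oxazolidin-2-one
Product: 5 (2S)-2-methyl-5-(trimethylsilyl)pent-4-yn-1-ol
Conditions: LiBH4, MeOH (1 equiv), Et2O, 0 °C
Reagents that add atoms: none
Why: Reductive cleavage of the N-acyloxazolidinone by LiBH4 at the more electrophilic exocyclic carbonyl should give the primary alcohol without touching the stereocentre or the silylalkyne, and releases the auxiliary.

Step 3
Reactants: 5 (2S)-2-methyl-5-(trimethylsilyl)pent-4-yn-1-ol
Product: 6 (2S)-2-methyl-5-(trimethylsilyl)pent-4-ynal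
Conditions: Dess–Martin periodinane, pyridine, CH2Cl2, 0 → 23 °C
Reagents that add atoms: none
Why: Dess–Martin oxidation under buffered, non-enolising conditions should give the α-branched aldehyde without epimerisation; it is used at once in step 5.

Step 4
Reactants: 7 4-hydroxy-3-methylfuran-2(5H)-one (3-methyltetronic acid)
Product: 8 4-methoxy-3-methylfuran-2(5H)-one
Conditions: Me2SO4, K2CO3, acetone, reflux
Reagents that add atoms: dimethyl sulfate, COS(=O)(=O)OC
Why: O-Alkylation of the vinylogous acid by the hard electrophile dimethyl sulfate masks the acidic OH as a vinylogous methyl ester and leaves C5 as the only acidic carbon.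

Step 5
Reactants: 8 4-methoxy-3-methylfuran-2(5H)-one; 6 (2S)-2-methyl-5-(trimethylsilyl)pent-4-ynal
Product: 10 5-[(2S)-1-hydroxy-2-methyl-5-(trimethylsilyl)pent-4-yn-1-yl]-4-methoxy-3-methylfuran-2(5H)-one (mixture of diastereomers at C5 and the carbinol carbon), via lithium furanolate 9 (not isolated)
Conditions: LiN(i-Pr)2, THF, −78 °C; then 6, −78 °C; aq. NH4Cl
Reagents that add atoms: LiN(i-Pr)2, CC(C)[N-]C(C)C.[Li+] (lithium kept only in 9)
Why: Vinylogous (γ-selective) aldol addition, in which C5 deprotonation gives the 2-oxidofuran dienolate 9 that adds through C5 to the aldehyde faster than the aldehyde α-centre can enolise; the two new centres are destroyed in step 6, so their configuration does not matter.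

Step 6
Reactants: 10 5-[(2S)-1-hydroxy-2-methyl-5-(trimethylsilyl)pent-4-yn-1-yl]-4-methoxy-3-methylfuran-2(5H)-one
Product: 12 (5Z)-4-methoxy-3-methyl-5-[(2S)-2-methyl-5-(trimethylsilyl)pent-4-yn-1-ylidene]furan-2(5H)-one, via mesylate 11 (not isolated)
Conditions: MsCl, Et3N, CH2Cl2, 0 °C; then DBU, 0 → 23 °C
Reagents that add atoms: methanesulfonyl chloride, CS(=O)(=O)Cl (its atoms are kept only in 11)
Why: Mesylation and DBU-induced E1cB elimination through the C5 furanolate (aldol condensation/dehydration) should favour the Z alkene, in which the chain lies syn to the ring oxygen and avoids allylic strain with the C4 methoxy group.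

Step 7
Reactants: 12 (5Z)-4-methoxy-3-methyl-5-[(2S)-2-methyl-5-(trimethylsilyl)pent-4-yn-1-ylidene]furan-2(5H)-one
Product: 13 (5Z)-4-methoxy-3-methyl-5-[(2S)-2-methylpent-4-yn-1-ylidene]furan-2(5H)-one
Conditions: Bu4NF, AcOH, THF, 0 °C
Reagents that add atoms: none
Why: Fluoride-induced protodesilylation of the alkynylsilane, with acetic acid buffering so that the enol lactone and the allylic stereocentre are not exposed to base.

Step 8
Reactants: 14 3-bromofuran; 15 4-bromofuran-2-carbaldehyde
Product: 17 (4-bromofuran-2-yl)(furan-3-yl)methanol (racemic), via 3-lithiofuran 16 (not isolated)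
Conditions: n-BuLi, THF, −78 °C; then 15, −78 °C; aq. NH4Cl
Reagents that add atoms: n-BuLi, [Li]CCCC (lithium kept only in 16)
Why: Bromine–lithium exchange at −78 °C, where 3-lithiofuran does not isomerise, followed by 1,2-addition to the aldehyde, which is much faster than exchange at the ring bromide of 15.

Step 9
Reactants: 17 (4-bromofuran-2-yl)(furan-3-yl)methanol
Product: 18 4-bromo-2-(furan-3-ylmethyl)furan
Conditions: Et3SiH (excess), CF3CO2H, CH2Cl2, −20 → 0 °C
Reagents that add atoms: none
Why: Ionic hydrogenation, in which acid ionises the carbinol to a cation stabilised by both furans and Et3SiH traps it at the exocyclic carbon, restoring both aromatic rings and leaving the ring bromide alone.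

Step 10
Reactants: 18 4-bromo-2-(furan-3-ylmethyl)furan; 19 oxetane
Product: 21 3-[5-(furan-3-ylmethyl)furan-3-yl]propan-1-ol, via 4-lithiofuran 20 (not isolated)
Conditions: t-BuLi (2 equiv), Et2O, −78 °C; then 19, BF3·OEt2, −78 °C; aq. NaHCO3
Reagents that add atoms: t-BuLi, [Li]C(C)(C)C (lithium kept only in 20)
Why: Bromine–lithium exchange gives the β-lithiofuran 20, which opens BF3-activated oxetane by SN2 attack at −78 °C (Lewis-acid-promoted oxetane opening by an organolithium), placing the three-carbon chain on C4 of ring A.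

Step 11
Reactants: 21 3-[5-(furan-3-ylmethyl)furan-3-yl]propan-1-ol
Product: 22 3-[5-(furan-3-ylmethyl)furan-3-yl]propanal
Conditions: Dess–Martin periodinane, pyridine, CH2Cl2, 0 → 23 °C
Reagents that add atoms: none
Why: Dess–Martin oxidation of the primary alcohol, buffered with pyridine to protect the acid-sensitive furans.

Step 12
Reactants: 22 3-[5-(furan-3-ylmethyl)furan-3-yl]propanal
Product: 23 4-(4,4-dibromobut-3-en-1-yl)-2-(furan-3-ylmethyl)furan
Conditions: CBr4, PPh3, Zn dust, CH2Cl2, 23 °C; then 22, 0 → 23 °C
Reagents that add atoms: carbon tetrabromide, BrC(Br)(Br)Br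
Why: Ramirez–Corey–Fuchs dibromoolefination (Wittig reaction of Ph3P=CBr2), with the ylide preformed using zinc so that no Ph3PBr2 or HBr meets the furans.

Step 13
Reactants: 13 (5Z)-4-methoxy-3-methyl-5-[(2S)-2-methylpent-4-yn-1-ylidene]furan-2(5H)-one; 23 4-(4,4-dibromobut-3-en-1-yl)-2-(furan-3-ylmethyl)furan
Product: 27 (5Z)-5-[(2S,4E,6E)-9-[5-(furan-3-ylmethyl)furan-3-yl]-2,6-dimethylnona-4,6-dien-1-ylidene]-4-methoxy-3-methylfuran-2(5H)-one, via alkenylzirconocene chloride 24 (not isolated), via alkenylzinc bromide 25 (not isolated), via Z-bromodiene 26 (not isolated)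
Conditions: Cp2Zr(H)Cl (about 1 equiv), THF, 23 °C; ZnBr2, 0 °C; 23, PdCl2(DPEphos) (cat.), 0 → 23 °C; then Me2Zn, Pd(P(t-Bu)3)2 (cat.), 23 °C
Reagents that add atoms: dimethylzinc, C[Zn]C (one methyl ends in 27); Cp2Zr(H)Cl, [H][Zr+2]Cl.c1cc[cH-]c1.c1cc[cH-]c1 (zirconium kept only in 24); ZnBr2, Br[Zn]Br (zinc kept only in 25)
Why: syn-Hydrozirconation of the terminal alkyne of 13 puts zirconium on the terminal carbon to give the (E)-alkenylzirconocene 24, which ZnBr2 converts into alkenylzinc 25; zerovalent palladium bearing the wide-bite-angle DPEphos ligand then inserts only into the C–Br bond of 23 that is trans to the CH2CH2–ring A chain (the less hindered one), and transmetalation and reductive elimination form the central σ-bond of the diene, leaving the (Z)-bromodiene 26. In the same flask zerovalent palladium with the bulky P(t-Bu)3 ligand inserts into the remaining, more hindered C–Br bond and Me2Zn delivers the methyl group with retention, because transmetalation and reductive elimination on the monophosphine complex should outrun the isomerisation of the dienylpalladium intermediate that leads to inversion with chelating ligands. The closest known reaction type is the tandem Negishi coupling of 1,1-dibromo-1-alkenes (trans-selective monoalkenylation, then stereoretentive alkylation), here fed by an in situ hydrozirconation. No ring is closed and no stereocentre is formed; the (S) centre lies two carbons from the reacting alkyne and is not touched. The step needs chemoselectivity of Zr–H for the alkyne over the lactone carbonyl (secured by the low electrophilicity of the vinylogous-carbonate-like methyl tetronate and by using close to one equivalent of Cp2Zr(H)Cl), mono- and trans-selectivity in the first coupling (secured by the steric difference between the two bromides and the much lower reactivity of the bromodiene) and retention in the second (secured by the ligand switch).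

Step 14
Reactants: 27 (5Z)-5-[(2S,4E,6E)-9-[5-(furan-3-ylmethyl)furan-3-yl]-2,6-dimethylnona-4,6-dien-1-ylidene]-4-methoxy-3-methylfuran-2(5H)-one
Product: 28 (5Z)-5-[(2S,4E,6E)-9-[5-(furan-3-ylmethyl)furan-3-yl]-2,6-dimethylnona-4,6-dien-1-ylidene]-4-hydroxy-3-methylfuran-2(5H)-one
Conditions: n-PrSLi (from n-PrSH, n-BuLi), HMPA, 23 °C; then cold 1 M HCl
Reagents that add atoms: none
Why: SN2 O-demethylation of the vinylogous methyl ester by the soft thiolate, with the tetronate anion as a good leaving group, under conditions too weakly basic to disturb the allylic stereocentre, the diene or the furans; acidification should release the free tetronic acid.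

**Compound list**

1 | (4R)-4-benzyl-3-propanoyl-1,3-oxazolidin-2-one | CCC(=O)N1[C@H](Cc2ccccc2)COC1=O | starting material
2 | 3-bromo-1-(trimethylsilyl)prop-1-yne | C[Si](C)(C)C#CCBr | starting material
3 | sodium (Z)-enolate of 1 | C/C=C(\[O-])N1[C@H](Cc2ccccc2)COC1=O.[Na+] | intermediate
4 | (4R)-4-benzyl-3-[(2S)-2-methyl-5-(trimethylsilyl)pent-4-ynoyl]-1,3-oxazolidin-2-one | O=C([C@@H](C)CC#C[Si](C)(C)C)N1[C@H](Cc2ccccc2)COC1=O | intermediate
5 | (2S)-2-methyl-5-(trimethylsilyl)pent-4-yn-1-ol | OC[C@@H](C)CC#C[Si](C)(C)C | intermediate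
6 | (2S)-2-methyl-5-(trimethylsilyl)pent-4-ynal | O=C[C@@H](C)CC#C[Si](C)(C)C | intermediate
7 | 4-hydroxy-3-methylfuran-2(5H)-one (3-methyltetronic acid) | CC1=C(O)COC1=O | starting material
8 | 4-methoxy-3-methylfuran-2(5H)-one | CC1=C(OC)COC1=O | intermediate
9 | 2-(lithiooxy)-4-methoxy-3-methylfuran (lithium furanolate of 8) | COc1coc(O[Li])c1C | intermediate
10 | 5-[(2S)-1-hydroxy-2-methyl-5-(trimethylsilyl)pent-4-yn-1-yl]-4-methoxy-3-methylfuran-2(5H)-one (diastereomer mixture) | CC1=C(OC)C(C(O)[C@@H](C)CC#C[Si](C)(C)C)OC1=O | intermediate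
11 | methanesulfonate of 10 | CC1=C(OC)C(C(OS(C)(=O)=O)[C@@H](C)CC#C[Si](C)(C)C)OC1=O | intermediate
12 | (5Z)-4-methoxy-3-methyl-5-[(2S)-2-methyl-5-(trimethylsilyl)pent-4-yn-1-ylidene]furan-2(5H)-one | CC1=C(OC)/C(=C/[C@@H](C)CC#C[Si](C)(C)C)OC1=O | intermediate
13 | (5Z)-4-methoxy-3-methyl-5-[(2S)-2-methylpent-4-yn-1-ylidene]furan-2(5H)-one | CC1=C(OC)/C(=C/[C@@H](C)CC#C)OC1=O | intermediate
14 | 3-bromofuran | Brc1ccoc1 | starting material
15 | 4-bromofuran-2-carbaldehyde | O=Cc1cc(Br)co1 | starting material
16 | 3-lithiofuran | [Li]c1ccoc1 | intermediate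
17 | (4-bromofuran-2-yl)(furan-3-yl)methanol (racemic) | OC(c1ccoc1)c1cc(Br)co1 | intermediate
18 | 4-bromo-2-(furan-3-ylmethyl)furan | Brc1coc(Cc2ccoc2)c1 | intermediate
19 | oxetane | C1COC1 | starting material
20 | 2-(furan-3-ylmethyl)-4-lithiofuran | [Li]c1coc(Cc2ccoc2)c1 | intermediate
21 | 3-[5-(furan-3-ylmethyl)furan-3-yl]propan-1-ol | OCCCc1coc(Cc2ccoc2)c1 | intermediate
22 | 3-[5-(furan-3-ylmethyl)furan-3-yl]propanal | O=CCCc1coc(Cc2ccoc2)c1 | intermediate
23 | 4-(4,4-dibromobut-3-en-1-yl)-2-(furan-3-ylmethyl)furan | BrC(Br)=CCCc1coc(Cc2ccoc2)c1 | intermediate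
24 | (E)-alkenylzirconocene chloride from 13 (cyclopentadienyl rings written as cyclopentadienide ions) | CC1=C(OC)/C(=C/[C@@H](C)C/C=C/[Zr+2]Cl)OC1=O.c1cc[cH-]c1.c1cc[cH-]c1 | intermediate
25 | (E)-alkenylzinc bromide from 24 | CC1=C(OC)/C(=C/[C@@H](C)C/C=C/[Zn]Br)OC1=O | intermediate
26 | (5Z)-5-[(2S,4E,6Z)-6-bromo-9-[5-(furan-3-ylmethyl)furan-3-yl]-2-methylnona-4,6-dien-1-ylidene]-4-methoxy-3-methylfuran-2(5H)-one | CC1=C(OC)/C(=C/[C@@H](C)C/C=C/C(Br)=C/CCc2coc(Cc3ccoc3)c2)OC1=O | intermediate
27 | (5Z)-5-[(2S,4E,6E)-9-[5-(furan-3-ylmethyl)furan-3-yl]-2,6-dimethylnona-4,6-dien-1-ylidene]-4-methoxy-3-methylfuran-2(5H)-one | CC1=C(OC)/C(=C/[C@@H](C)C/C=C/C(C)=C/CCc2coc(Cc3ccoc3)c2)OC1=O | intermediate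
28 | (5Z)-5-[(2S,4E,6E)-9-[5-(furan-3-ylmethyl)furan-3-yl]-2,6-dimethylnona-4,6-dien-1-ylidene]-4-hydroxy-3-methylfuran-2(5H)-one | CC1=C(O)/C(=C/[C@@H](C)C/C=C/C(C)=C/CCc2coc(Cc3ccoc3)c2)OC1=O | target

**Count**

Total steps: 14. Longest linear sequence: 8 steps (1, 2, 3, 5, 6, 7, 13, 14).

**Steps most likely to fail**

Step 13. The methylation may partly invert the olefin geometry if the DPEphos-bound palladium left from the first coupling turns the bromodiene over through its isomerised dienylpalladium form. Zr–H may also attack the enol lactone, or a second alkenylation may compete. The fallback sets out from 23 and 13 and returns at 27, with both geometries fixed before a two-component coupling. Compound 23 is treated with n-BuLi (2.2 equiv, THF, −78 °C) and then MeI to give the 2-alkyne 2-(furan-3-ylmethyl)-4-(pent-3-yn-1-yl)furan F1. Hydrozirconation of F1 with excess Cp2Zr(H)Cl (THF, 40 °C, which equilibrates zirconium to the methyl-bearing carbon) and quenching with I2 should give the alkenyl iodide 2-(furan-3-ylmethyl)-4-[(3E)-4-iodopent-3-en-1-yl]furan F2. Separately, 13 is converted by copper-catalysed formal hydroboration (B2pin2, CuCl, NaOt-Bu, Xantphos, MeOH, THF, 23 °C) into the (E)-alkenyl pinacolboronate F3. Suzuki–Miyaura coupling of F2 with F3 (Pd(dppf)Cl2, K3PO4, DMF/H2O, 23 °C) should then give 27.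

Step 9. The bis-furyl cation may alkylate other furan rings (Friedel–Crafts oligomerisation), or acid may open a furan ring, before hydride transfer occurs. The fallback sets out from 15, returns at 18, replaces steps 8 and 9, and involves neither a carbocation nor acid. Compound 15 is condensed with TsNHNH2 (MeOH, 23 °C) to the tosylhydrazone N'-[(4-bromofuran-2-yl)methylidene]-4-methylbenzenesulfonohydrazide F4. Transition-metal-free reductive coupling of F4 with furan-3-ylboronic acid (K2CO3, dioxane, 110 °C; diazo formation, 1,2-boron-to-carbon shift, protodeboronation) should give 18 directly.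

Step 10. The β-lithiofuran 20 may be quenched by proton transfer from the acidic bis-furyl CH2 group, or may isomerise to an α-lithio species, before it opens the oxetane; BF3 may also attack the furans. The fallback sets out from 18, returns at 22, and bypasses 21 and step 11. Negishi coupling of 18 with commercial [2-(1,3-dioxolan-2-yl)ethyl]zinc bromide (Pd(OAc)2, SPhos, THF, 50 °C) should give the acetal 2-{2-[5-(furan-3-ylmethyl)furan-3-yl]ethyl}-1,3-dioxolane F5. Mild hydrolysis of F5 (pyridinium p-toluenesulfonate, acetone/H2O, 50 °C) should give 22.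

**Further compounds**

F1 | step 13 | 2-(furan-3-ylmethyl)-4-(pent-3-yn-1-yl)furan | CC#CCCc1coc(Cc2ccoc2)c1
F2 | step 13 | 2-(furan-3-ylmethyl)-4-[(3E)-4-iodopent-3-en-1-yl]furan | I/C(C)=C/CCc1coc(Cc2ccoc2)c1
F3 | step 13 | (5Z)-4-methoxy-3-methyl-5-[(2S,4E)-2-methyl-5-(4,4,5,5-tetramethyl-1,3,2-dioxaborolan-2-yl)pent-4-en-1-ylidene]furan-2(5H)-one | CC1=C(OC)/C(=C/[C@@H](C)C/C=C/B2OC(C)(C)C(C)(C)O2)OC1=O
F4 | step 9 | N'-[(4-bromofuran-2-yl)methylidene]-4-methylbenzenesulfonohydrazide | Cc1ccc(cc1)S(=O)(=O)N/N=C/c1cc(Br)co1
F5 | step 10 | 2-{2-[5-(furan-3-ylmethyl)furan-3-yl]ethyl}-1,3-dioxolane | C1(CCc2coc(Cc3ccoc3)c2)OCCO1
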